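- A pitfall here is to read this series by its third substrate, which goes from 1.1 M to 1.9 M in the earlier runs and from 1.00 M to 1.70 M in the new flasks.

all flasks: starting material 0.20 M
- north-east: coupling partner 0.50 M; second substrate 0.10 M; third substrate 1.1 M; protic impurity 0.060 M; run made earlier
- south: coupling partner 0.50 M; second substrate 0.10 M; third substrate 1.4 M; protic impurity 0.060 M; run made earlier
- south-west: coupling partner 0.50 M; second substrate 0.10 M; third substrate 1.9 M; protic impurity 0.060 M; run made earlier
- noon: coupling partner 0.500 M; second substrate 0.100 M; third substrate 1.00 M; protic impurity 0.0600 M; time 6.0 h
- winter: coupling partner 0.500 M; second substrate 0.100 M; third substrate 1.30 M; protic impurity 0.0600 M; time 6.0 h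
- dusk: coupling partner 0.500 M; second substrate 0.100 M; third substrate 1.70 M; protic impurity 0.0600 M; time 6.0 h

| run | time / h | side product / % | starting material / % | target / % |
|---|---|---|---|---|
| north-east | 0.500 | 0 | 82.4 | 6.7 |
| north-east | 0.833 | 0.8 | 77.0 | 12.4 |
| north-east | 1.50 | 3.2 | 63.9 | 18.8 |
| north-east | 3.00 | 5.1 | 48.4 | 27.0 |
| north-east | 6.00 | 9.0 | 27.1 | 37.8 |
| south | 0.500 | 2.2 | 85.1 | 6.9 |
| south | 1.50 | 0 | 64.3 | 19.0 |
| south | 3.00 | 3.1 | 46.4 | 27.4 |
| south | 4.00 | 7.3 | 38.3 | 29.7 |
| south | 6.00 | 9.5 | 28.7 | 38.6 |
| south-west | 1.33 | 0.3 | 66.4 | 16.9 |
| south-west | 2.50 | 3.3 | 52.2 | 26.7 |
| south-west | 4.00 | 4.6 | 37.8 | 32.2 |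
| south-west | 5.00 | 7.5 | 29.8 | 33.5 |
| south-west | 6.00 | 9.1 | 26.7 | 37.7 |

(readings scatter by 1 percentage point)

- percent here means starting material units held: one side product counts as two
- steps thought possible: starting material + coupling partner -> target; starting material + protic impurity -> quenched substrate; starting material + target -> side product; second substrate + coupling partner -> second product; third substrate + coupling partner -> third product

1. which of these there is most of at the end, counted by the starting material in it, noon (target / side product / starting material)
2. which of these there is most of at the end, counted by the starting material in it, winter (target / side product / starting material)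
3. which of these there is most of at the end, counted by the starting material in it, dusk (target / side product / starting material)
4. how much there is at the end of the one of these that leads, in percent of the starting material charged: noon
5. how much there is at the end of the one of these that leads, in percent of the starting material charged: winter
6. how much there is at the end of the one of these that leads, in percent of the starting material charged: dusk

- Look instead at the quench ceiling, c(protic impurity)/c(starting material) = 30.0%: the part of the charged starting material that protic impurity can take, one for one, as quenched substrate. Protic impurity is the limiting reagent of that step, with 0.0600 M against 0.20 M, and the north-east recipe has the same ratio as noon.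
- The readings at 6.0 h leave a mean balance gap of 25.3%, less than the ceiling, so the quench is near its limit but still short of it.
- The ceiling leaves 70.0% for the other three species, but it doesn't say how they divide, so one number is not enough. The division has to be read from the runs.
- Replacing the three end readings by their mean gives my reckoning: target 38.0% against starting material 27.5%, so target leads in noon, winter and dusk.
- The error of that mean is testable: south-west minus north-east target is −0.1 percentage points, while a difference of two readings scatters by 1.4 points. Noon, though, lies just below the tested range.
- The forecast names target, target and target at 37.8%, 37.8% and 37.8%, slightly below my mean, and says "Smoothing the time trend gives target leading".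
- The flasks give target at 37.6% in noon, target at 37.5% in winter and target at 37.5% in dusk.

    starting material + coupling partner → target (k = 0.350 M⁻¹ h⁻¹)
    starting material + protic impurity → quenched substrate (k = 3.20 M⁻¹ h⁻¹)
    starting material + target → side product (k = 0.350 M⁻¹ h⁻¹)
    second substrate + coupling partner → second product (k = 1.40 M⁻¹ h⁻¹)
    third substrate + coupling partner → third product (k = 0.00220 M⁻¹ h⁻¹)

- Dusk holds 25.9% quenched substrate, under its ceiling of 30.0%, with 14% of its protic impurity left. In the neighbour of dusk charged with 0.80 M starting material, the same reckoning gives a ceiling of 7.50%. That neighbour reaches it, with 7.50% quenched substrate and 0.00715% of its protic impurity left. Its target stands at 19.2% and its side product at 31.1%, while starting material leads at 42.2%.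

(The data stem from a simulated flask for an exercise.)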